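Ring B is disconnected at the C7–C8 bond: the 8‑hydroxyl next to the 7‑isopropenyl group (array O–C8–C7–C11=C12) is the retron of an intramolecular carbonyl‑ene reaction. A ring A aldehyde carrying a prenyl group on quaternary C5 and an ether oxygen on C9 is cyclised under chelation by Me2AlCl; this one operation closes ring B, creates the isopropenyl group and sets C7 and C8. The precursor is a monocyclic cyclohexane made by enantioselective conjugate addition/enolate alkylation of 2‑methylcyclohexenone, Felkin‑controlled dithiane addition and face‑selective hydroboration. Both (Z)‑hexenoates are introduced last as ynoates and semi‑hydrogenated.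

Key step: step 10

Remark: eremophilane numbering is used for all compounds (ring A = C1–C5, C10; ring B = C5–C10; C11–C13 = isopropenyl on C7; C14 = methyl on C5; C15 = methyl on C4; β = face of C14); the target is read as (3R,4R,5R,7S,8R,9S,10R) with a trans ring fusion; SEM = 2‑(trimethylsilyl)ethoxymethyl.

Step 1
Reactants: 1 2‑methylcyclohex‑2‑en‑1‑one; 2 vinylmagnesium bromide; 3 ethyl bromoacetate
Product: 5 ethyl 2‑[(1S,2S)‑1‑methyl‑6‑oxo‑2‑vinylcyclohexyl]acetate, via bromomagnesium enolate 4 (not isolated)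
Conditions: 2, Cu(OTf)2 (3 mol %), chiral imidazolinium chloride (carbene ligand precursor, 4 mol %, antipode giving S at the vinyl‑bearing carbon), Et2O, −30 °C; then 3, DMPU, −30 → 20 °C
Reagents that add atoms: vinylmagnesium bromide C=C[Mg]Br; ethyl bromoacetate CCOC(=O)CBr
Why: Copper‑catalysed enantioselective conjugate addition of a Grignard reagent to an α‑substituted cyclic enone sets C10 under ligand control, and alkylation of the regiodefined magnesium enolate places the CH2CO2Et group on C5 anti to the new vinyl group (C14 cis to vinyl).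

Step 2
Reactants: 5 keto ester
Product: 7 ethyl 2‑[(1S,2R)‑2‑formyl‑1‑methyl‑6‑oxocyclohexyl]acetate, via secondary ozonide 6 (not isolated)
Conditions: O3, CH2Cl2, −78 °C; then Me2S, −78 → 20 °C
Reagents that add atoms: ozone [O-][O+]=O
Why: Ozonolysis with reductive work‑up cleaves the only alkene to the C9 aldehyde under neutral conditions that should not epimerise C10.

Step 3
Reactants: 7 keto aldehyde; 8 1,3‑dithiane
Product: 10 (5S,9S,10R) keto ester with C10 side chain CH(OSEM)(1,3‑dithian‑2‑yl), via lithium alkoxide 9 (not isolated)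
Conditions: 8, n‑BuLi, THF, −30 °C; 7, −78 °C; then Me3SiCH2CH2OCH2Cl, DMPU, −78 → 0 °C
Reagents that add atoms: 1,3‑dithiane C1CSCSC1; 2‑(trimethylsilyl)ethoxymethyl chloride C[Si](C)(C)CCOCCl
Why: 2‑Lithio‑1,3‑dithiane (formyl anion equivalent) adds to the aldehyde faster than to the hindered ketone or the ester; Felkin–Anh attack anti to quaternary C5, with C1H2 flanking the carbonyl oxygen, sets C9 as in the target, and the alkoxide is trapped as the chelating SEM ether.

Step 4
Reactants: 10 SEM ether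
Product: 12 (5S,9S,10R) enol triflate (C3=C4–OTf), via potassium enolate 11 (not isolated)
Conditions: KN(SiMe3)2, THF, −78 °C; then PhNTf2, −78 → 0 °C
Reagents that add atoms: N‑phenyl‑bis(trifluoromethanesulfonimide) O=S(=O)(N(c1ccccc1)S(=O)(=O)C(F)(F)F)C(F)(F)F
Why: Only C3 carries enolisable ketone hydrogens (C5 is quaternary), so deprotonation and O‑sulfonylation should give a single enol triflate.

Step 5
Reactants: 12 enol triflate; 13 methylmagnesium bromide
Product: 14 (5S,9S,10R) alkene (C3=C4 with C15 on C4)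
Conditions: 13, Fe(acac)3 (5 mol %), THF/NMP, −30 °C
Reagents that add atoms: methylmagnesium bromide C[Mg]Br
Why: Iron‑catalysed cross‑coupling of an alkenyl triflate with a Grignard reagent (Kumada type) installs C15 and leaves the ester untouched at low temperature.

Step 6
Reactants: 14 alkene
Product: 16 (3R,4R,5R,9S,10R) alcohol (3α‑OH, 4β‑CH3, 5β‑CH3, 5α‑CH2CO2Et), via alkylborane 15 (not isolated)
Conditions: BH3·THF, THF, 0 → 20 °C; then Me3NO·2H2O, diglyme, 80 °C
Reagents that add atoms: trimethylamine N‑oxide C[N+](C)(C)[O-]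
Why: Hydroboration–oxidation puts boron on the less substituted C3 and hydrogen on C4 in a syn addition from the α face, anti to the pseudoaxial C14 on neighbouring C5 (the equatorial C10 side chain fixes the half‑chair), giving 3α‑OH trans to 4β‑CH3; the amine oxide oxidises C–B with retention and spares sulfur.

Step 7
Reactants: 16 alcohol
Product: 17 (3R,4R,5R,9S,10R) aldehyde (C5–CH2–CHO)
Conditions: i‑Bu2AlH (2.2 equiv), CH2Cl2, −78 °C; aq. potassium sodium tartrate
Reagents that add atoms: none
Why: Partial reduction of the ethyl ester stops at the aluminium hemiacetal, which is stable at −78 °C and releases the C7 aldehyde on work‑up.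

Step 8
Reactants: 17 aldehyde; 18 isopropyltriphenylphosphonium iodide
Product: 19 (3R,4R,5R,9S,10R) prenyl compound (C5–CH2–CH=C(CH3)2)
Conditions: 18, n‑BuLi, THF, 0 °C; 17, −78 → 20 °C
Reagents that add atoms: isopropyltriphenylphosphonium iodide CC(C)[P+](c1ccccc1)(c1ccccc1)c1ccccc1.[I-]
Why: Wittig olefination with the unstabilised isopropylidene ylide builds the prenyl (ene donor) group without touching a stereocentre.

Step 9
Reactants: 19 prenyl compound
Product: 20 (3R,4R,5R,9S,10R) α‑SEM‑oxy aldehyde (C10–CH(OSEM)–CHO)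
Conditions: MeI, CaCO3, MeCN/H2O 9:1, 45 °C
Reagents that add atoms: water O
Why: S‑Methylation turns the dithiane into a leaving group and water hydrolyses it under buffered, non‑oxidising conditions that should spare the trisubstituted alkene, the SEM ether and the C9 configuration.

Step 10
Reactants: 20 α‑SEM‑oxy aldehyde
Product: 21 (3R,4R,5R,7S,8R,9S,10R)‑9‑(SEM‑oxy)eremophil‑11‑ene‑3,8‑diol
Conditions: Me2AlCl (3.5 equiv), CH2Cl2, −78 → −30 °C; aq. potassium sodium tartrate
Reagents that add atoms: none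
Why: Me2AlCl (one equivalent is consumed by the 3‑OH) binds the C8 aldehyde oxygen and the C9 ether oxygen in a five‑membered chelate, and C7 of the prenyl alkene attacks the activated carbonyl while a hydrogen of a C11 methyl passes to oxygen in a concerted type 1 intramolecular carbonyl‑ene reaction, forming the C7–C8 bond, the 8‑hydroxyl and the C11=C12 isopropenyl group at once. The closest known reactions are the Lewis‑acid cyclisation of citronellal to isopulegol and Me2AlCl‑promoted ene cyclisations of unsaturated aldehydes. Ring B closes as a six‑membered ring along the tether C8–C9–C10–C5–C6–C7 through a chair‑like transition state fused trans to ring A. C7 is controlled by the axial C14 methyl on C5: C11 must sit equatorial to avoid a syn‑axial clash, which gives the 7α‑isopropenyl group. C8 is controlled by the chelate: with O8 held syn to O9, C7 can only reach the carbonyl face on the C10 side, which gives the 8,9‑cis arrangement with the axial 8α‑OH. The step needs this cis selectivity against the usual all‑equatorial outcome and ene selectivity against chloride capture or isomerisation to the isopropylidene; the first should be secured by the chelating ether on C9, the second by Me2AlCl acting as proton scavenger at low temperature.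

Step 11
Reactants: 21 SEM ether
Product: 22 (3R,4R,5R,7S,8R,9S,10R)‑eremophil‑11‑ene‑3,8,9‑triol
Conditions: Bu4NF, DMPU, 4 Å molecular sieves, 80 °C
Reagents that add atoms: none
Why: Fluoride attacks silicon and the SEM group fragments without an oxocarbenium ion, so the cis 8‑OH should not be tied into a cyclic formal and the isopropenyl group sees no acid.

Step 12
Reactants: 22 triol; 23 hex‑2‑ynoic acid
Product: 24 (3R,4R,5R,7S,8R,9S,10R)‑8‑hydroxyeremophil‑11‑ene‑3,9‑diyl bis(hex‑2‑ynoate)
Conditions: 23 (2.2 equiv), DCC, DMAP (cat.), CH2Cl2, −20 → 0 °C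
Reagents that add atoms: hex‑2‑ynoic acid CCCC#CC(=O)O
Why: Steglich esterification should acylate the two equatorial hydroxyls (C3, C9) and leave the axial 8‑OH, flanked by the C7 and C9 substituents, free; low temperature limits DMAP addition to the ynoate and 9→8 acyl migration.

Step 13
Reactants: 24 bis(ynoate)
Product: 25 target, (3R,4R,5R,7S,8R,9S,10R)‑8‑hydroxyeremophil‑11‑ene‑3,9‑diyl bis[(2Z)‑hex‑2‑enoate]
Conditions: H2 (1 atm), Pd/CaCO3 poisoned with Pb(OAc)2 (Lindlar catalyst), quinoline, EtOAc, 20 °C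
Reagents that add atoms: none
Why: Lindlar semi‑hydrogenation adds H2 syn to both conjugated alkynes to give the (Z)‑enoates, and quinoline should keep the 1,1‑disubstituted isopropenyl alkene and the new enoates from further reduction.

Compound list
1 | 2‑methylcyclohex‑2‑en‑1‑one | CC1=CCCCC1=O | starting material
2 | vinylmagnesium bromide | C=C[Mg]Br | starting material
3 | ethyl bromoacetate | CCOC(=O)CBr | starting material
4 | bromomagnesium (S)‑2‑methyl‑3‑vinylcyclohex‑1‑en‑1‑olate | CC1=C(O[Mg]Br)CCC[C@H]1C=C | intermediate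
5 | ethyl 2‑[(1S,2S)‑1‑methyl‑6‑oxo‑2‑vinylcyclohexyl]acetate | CCOC(=O)C[C@]1(C)C(=O)CCC[C@H]1C=C | intermediate
6 | secondary ozonide of 5 (vinyl group as 1,2,4‑trioxolane) | CCOC(=O)C[C@]1(C)C(=O)CCC[C@H]1C2OCOO2 | intermediate
7 | ethyl 2‑[(1S,2R)‑2‑formyl‑1‑methyl‑6‑oxocyclohexyl]acetate | CCOC(=O)C[C@]1(C)C(=O)CCC[C@H]1C=O | intermediate
8 | 1,3‑dithiane | C1CSCSC1 | starting material
9 | lithium alkoxide of the C9 dithianyl carbinol | CCOC(=O)C[C@]1(C)C(=O)CCC[C@H]1[C@H](O[Li])C2SCCCS2 | intermediate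
10 | ethyl 2‑[(1S,2R)‑2‑{(S)‑(1,3‑dithian‑2‑yl)[2‑(trimethylsilyl)ethoxymethoxy]methyl}‑1‑methyl‑6‑oxocyclohexyl]acetate | CCOC(=O)C[C@]1(C)C(=O)CCC[C@H]1[C@H](OCOCC[Si](C)(C)C)C2SCCCS2 | intermediate
11 | potassium enolate of 10 (C3=C4–OK) | CCOC(=O)C[C@]1(C)C(O[K])=CCC[C@H]1[C@H](OCOCC[Si](C)(C)C)C2SCCCS2 | intermediate
12 | (5S,9S,10R) enol triflate (C3=C4–OTf) | CCOC(=O)C[C@]1(C)C(OS(=O)(=O)C(F)(F)F)=CCC[C@H]1[C@H](OCOCC[Si](C)(C)C)C2SCCCS2 | intermediate
13 | methylmagnesium bromide | C[Mg]Br | starting material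
14 | (5S,9S,10R) alkene (C3=C4, C15 on C4) | CCOC(=O)C[C@]1(C)C(C)=CCC[C@H]1[C@H](OCOCC[Si](C)(C)C)C2SCCCS2 | intermediate
15 | C3 alkylborane from 14 (3α‑BH2, 4β‑CH3) | CCOC(=O)C[C@]1(C)[C@@H](C)[C@H](B)CC[C@H]1[C@H](OCOCC[Si](C)(C)C)C2SCCCS2 | intermediate
16 | (3R,4R,5R,9S,10R) hydroxy ester (3α‑OH, 4β‑CH3, 5β‑CH3, 5α‑CH2CO2Et) | CCOC(=O)C[C@]1(C)[C@@H](C)[C@H](O)CC[C@H]1[C@H](OCOCC[Si](C)(C)C)C2SCCCS2 | intermediate
17 | (3R,4R,5R,9S,10R) hydroxy aldehyde (C5–CH2–CHO) | O=CC[C@]1(C)[C@@H](C)[C@H](O)CC[C@H]1[C@H](OCOCC[Si](C)(C)C)C2SCCCS2 | intermediate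
18 | isopropyltriphenylphosphonium iodide | CC(C)[P+](c1ccccc1)(c1ccccc1)c1ccccc1.[I-] | starting material
19 | (3R,4R,5R,9S,10R) prenyl dithiane (C5–CH2–CH=C(CH3)2) | CC(C)=CC[C@]1(C)[C@@H](C)[C@H](O)CC[C@H]1[C@H](OCOCC[Si](C)(C)C)C2SCCCS2 | intermediate
20 | (3R,4R,5R,9S,10R) α‑SEM‑oxy aldehyde (ene precursor) | CC(C)=CC[C@]1(C)[C@@H](C)[C@H](O)CC[C@H]1[C@H](OCOCC[Si](C)(C)C)C=O | intermediate
21 | (3R,4R,5R,7S,8R,9S,10R)‑9‑(SEM‑oxy)eremophil‑11‑ene‑3,8‑diol | C=C(C)[C@@H]1C[C@]2(C)[C@@H](C)[C@H](O)CC[C@H]2[C@H](OCOCC[Si](C)(C)C)[C@@H]1O | intermediate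
22 | (3R,4R,5R,7S,8R,9S,10R)‑eremophil‑11‑ene‑3,8,9‑triol | C=C(C)[C@@H]1C[C@]2(C)[C@@H](C)[C@H](O)CC[C@H]2[C@H](O)[C@@H]1O | intermediate
23 | hex‑2‑ynoic acid | CCCC#CC(=O)O | starting material
24 | (3R,4R,5R,7S,8R,9S,10R)‑8‑hydroxyeremophil‑11‑ene‑3,9‑diyl bis(hex‑2‑ynoate) | C=C(C)[C@@H]1C[C@]2(C)[C@@H](C)[C@H](OC(=O)C#CCCC)CC[C@H]2[C@H](OC(=O)C#CCCC)[C@@H]1O | intermediate
25 | (3R,4R,5R,7S,8R,9S,10R)‑8‑hydroxyeremophil‑11‑ene‑3,9‑diyl bis[(2Z)‑hex‑2‑enoate] | C=C(C)[C@@H]1C[C@]2(C)[C@@H](C)[C@H](OC(=O)/C=C\CCC)CC[C@H]2[C@H](OC(=O)/C=C\CCC)[C@@H]1O | target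

Total step count: 13. Longest linear sequence: 13 steps (1 → 25).

Steps most likely to fail

1. Step 10 (key step). The chelate may be lost, with aluminium bound only to the aldehyde oxygen; closure then runs through the chair with the metal‑bound oxygen equatorial and gives the C8 epimer. Ionisation to the C11 cation with chloride capture or proton loss to the isopropylidene isomer is a second failure path. The fallback makes the C8 configuration independent of the cyclisation. It sets out from 19: the 3‑OH is silylated (t‑BuMe2SiOTf, 2,6‑lutidine) to the silyl ether F1, and the dithiane is hydrolysed as in step 9 to the aldehyde F2. The same ene cyclisation, now with no demand on C8, gives the alcohol F3 (written as the 8β epimer; any C8 mixture is carried on). Dess–Martin oxidation gives the 8‑ketone F4, and LiBH(s‑Bu)3 at −78 °C, attacking from the equatorial side, should give the axial 8α‑alcohol F5. Bu4NF in DMPU removes both silicon groups and the route is rejoined at 22.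

2. Step 1. Transfer of the sp2 group may be poorly enantioselective (uncatalysed background addition, competing 1,2‑addition), and C‑alkylation of the hindered magnesium enolate may be slow. The fallback replaces the vinyl group by a primary alkyl Grignard reagent, the class for which this tandem addition/trapping on 2‑methylcyclohexenone is best established, and reaches the aldehyde without ozonolysis. It sets out from 1: the same copper‑catalysed sequence with (dimethylphenylsilyl)methylmagnesium chloride and 3 gives the silane F6. Fleming–Tamao oxidation (HBF4·OEt2; then H2O2, KF, KHCO3) gives the primary alcohol F7, and Dess–Martin oxidation returns the route at 7.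

3. Step 12. Discrimination between the equatorial 9‑OH and the axial 8‑OH may be insufficient, leading to over‑acylation or 9→8 acyl migration, and DMAP may add to the ynoate. The fallback differentiates the diol through a tin acetal. It sets out from 22 and 23: 23 is converted with (COCl)2 and catalytic DMF into hex‑2‑ynoyl chloride F8, and 22 is heated with Bu2SnO in MeOH to give the 8,9‑O‑dibutylstannylene acetal F9. One equivalent of F8 at 0 °C should acylate the activated equatorial O9; pyridine and a second equivalent of F8 then esterify the 3‑OH, returning the route at 24.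

Further compounds
F1 | step 10 | 3‑O‑tert‑butyldimethylsilyl ether of 19 | CC(C)=CC[C@]1(C)[C@@H](C)[C@H](O[Si](C)(C)C(C)(C)C)CC[C@H]1[C@H](OCOCC[Si](C)(C)C)C2SCCCS2
F2 | step 10 | 3‑O‑silyl α‑SEM‑oxy aldehyde | CC(C)=CC[C@]1(C)[C@@H](C)[C@H](O[Si](C)(C)C(C)(C)C)CC[C@H]1[C@H](OCOCC[Si](C)(C)C)C=O
F3 | step 10 | (8S)‑epimeric ene product, 3‑OTBS, 9‑OSEM (8β‑OH) | C=C(C)[C@@H]1C[C@]2(C)[C@@H](C)[C@H](O[Si](C)(C)C(C)(C)C)CC[C@H]2[C@H](OCOCC[Si](C)(C)C)[C@H]1O
F4 | step 10 | 8‑ketone, 3‑OTBS, 9‑OSEM | C=C(C)[C@@H]1C[C@]2(C)[C@@H](C)[C@H](O[Si](C)(C)C(C)(C)C)CC[C@H]2[C@H](OCOCC[Si](C)(C)C)C1=O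
F5 | step 10 | (8R)‑alcohol, 3‑OTBS, 9‑OSEM (8α‑OH) | C=C(C)[C@@H]1C[C@]2(C)[C@@H](C)[C@H](O[Si](C)(C)C(C)(C)C)CC[C@H]2[C@H](OCOCC[Si](C)(C)C)[C@@H]1O
F6 | step 1 | ethyl 2‑[1‑methyl‑2‑(dimethylphenylsilylmethyl)‑6‑oxocyclohexyl]acetate (5β‑CH3, 10β‑CH2Si) | CCOC(=O)C[C@]1(C)C(=O)CCC[C@H]1C[Si](C)(C)c2ccccc2
F7 | step 1 | ethyl 2‑[2‑(hydroxymethyl)‑1‑methyl‑6‑oxocyclohexyl]acetate (5β‑CH3, 10β‑CH2OH) | CCOC(=O)C[C@]1(C)C(=O)CCC[C@H]1CO
F8 | step 12 | hex‑2‑ynoyl chloride | CCCC#CC(=O)Cl
F9 | step 12 | 8,9‑O‑dibutylstannylene acetal of 22 | C=C(C)[C@@H]1C[C@]2(C)[C@@H](C)[C@H](O)CC[C@H]2[C@H](O3)[C@@H]1O[Sn]3(CCCC)CCCC
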